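The target is a C2-symmetric retro-carotenoid, so it is cut at the central C15–C15' single bond into two identical C20 halves, each traced back to one ring ester. The feature exploited is that in each cyclohexene ring the quaternary gem-dimethyl carbon C1 is bonded directly to sp2 C6 of the exocyclic C6=C7 alkene. An iron-hydride hydrogen-atom transfer turns the methallyl end of an acyclic (S)-silyloxy (Z)-enynoate into the tertiary C1 radical, which adds 6-exo-dig to C6 of the alkynoate, closing the ring and creating the C6=C7 enoate at once. The precursor is an acyclic C11 ester: methallyl group, silyloxy stereocentre, (Z)-trisubstituted alkene, alkynoate.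

Key step: step 5

Remark: (2Z)-3-methylpent-2-en-4-yn-1-ol (ethynyl cis to CH2OH) and 2-methylallylmagnesium chloride (THF solution) are taken as catalogue chemicals; atom positions follow carotenoid numbering (C1–C15, primes for the second half).

Step 1
Reactants: 1 (2Z)-3-methylpent-2-en-4-yn-1-ol
Product: 2 (2Z)-3-methylpent-2-en-4-ynal
Conditions: activated MnO2 (excess), Et2O, rt; filtered through Celite and carried on as a dried Et2O solution
Reagents that add atoms: none
Why: Allylic alcohol oxidation with MnO2, a neutral heterogeneous oxidant that should leave the terminal alkyne and the (Z)-geometry alone, while the volatile enynal is never concentrated to dryness.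

Step 2
Reactants: 2 (2Z)-3-methylpent-2-en-4-ynal; 3 2-methylallylmagnesium chloride
Product: 6 (4S,5Z)-2,6-dimethylocta-1,5-dien-7-yn-4-ol, via B-(2-methylallyl)diisopinocampheylborane 4 (not isolated), via diisopinocampheylborinate ester 5 (not isolated)
Conditions: (–)-Ipc2BOMe [from (+)-α-pinene, 1.25 equiv], 3 (1.1 equiv), Et2O, –78 °C to rt; 2 in Et2O, –78 °C; then 3 M NaOH, 30% H2O2, 0 °C to rt
Reagents that add atoms: 2-methylallylmagnesium chloride (3), CC(=C)C[Mg]Cl
Why: Brown asymmetric methallylboration through a chair six-membered transition state, in which the isopinocampheyl groups derived from (+)-α-pinene should steer the methallyl unit to the Si face of the aldehyde and so set the (S)-carbinol centre (later C3), before oxidative cleavage of the borinate.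

Step 3
Reactants: 6 (4S,5Z)-2,6-dimethylocta-1,5-dien-7-yn-4-ol; 7 tert-butyldimethylsilyl chloride
Product: 8 tert-butyl{[(4S,5Z)-2,6-dimethylocta-1,5-dien-7-yn-4-yl]oxy}dimethylsilane
Conditions: TBSCl, imidazole, DMF, rt
Reagents that add atoms: tert-butyldimethylsilyl chloride (7), CC(C)(C)[Si](C)(C)Cl
Why: Imidazole-promoted silylation of the secondary allylic alcohol gives a silyl ether that should survive organolithium, hydride, radical, Wittig and palladium conditions and is removed by fluoride at the end.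

Step 4
Reactants: 8 tert-butyl{[(4S,5Z)-2,6-dimethylocta-1,5-dien-7-yn-4-yl]oxy}dimethylsilane; 9 methyl chloroformate
Product: 11 methyl (4Z,6S)-6-[(tert-butyldimethylsilyl)oxy]-4,8-dimethylnona-4,8-dien-2-ynoate, via lithium acetylide 10 (not isolated)
Conditions: n-BuLi (1.05 equiv), THF, –78 °C; then ClCO2Me, –78 to –20 °C
Reagents that add atoms: methyl chloroformate (9), COC(=O)Cl
Why: Deprotonation of the terminal alkyne, the most acidic C–H bond present, and C-acylation of the lithium acetylide with a chloroformate is the standard alkynoate synthesis and leaves the silyl ether and both alkenes untouched.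

Step 5
Reactants: 11 methyl (4Z,6S)-6-[(tert-butyldimethylsilyl)oxy]-4,8-dimethylnona-4,8-dien-2-ynoate
Product: 12 methyl (2E)-2-[(4S)-4-[(tert-butyldimethylsilyl)oxy]-2,6,6-trimethylcyclohex-2-en-1-ylidene]acetate
Conditions: Fe(acac)3 (30 mol %), PhSiH3 (2.5 equiv), EtOH/HOCH2CH2OH 5:1, 0.02 M, degassed, 60 °C
Reagents that add atoms: none
Why: An iron hydride formed from Fe(acac)3 and PhSiH3 gives a hydrogen atom to the terminal CH2 of the 1,1-disubstituted alkene, the nucleophilic tertiary C1 radical adds to C6 (the β-carbon of the alkynoate), and the α-ester vinyl radical at C7 is reduced by divalent iron and protonated by ethanol, which returns trivalent iron. The closest known reaction type is the metal-hydride hydrogen-atom-transfer reductive coupling of alkenes with electron-poor π-acceptors (an intramolecular Giese addition), the alkynoate being a less common acceptor that is well established for tertiary radicals in tin-hydride chemistry. The one ring closes in the 6-exo-dig mode (ring atoms C1 to C6), favoured over 7-endo attack at C7 by tether length and by the polarity match at C6, with the (Z)-C4=C5 alkene holding C3 and C6 on the same side. No stereocentre is formed, and the C3 silyloxy centre is remote from both radical centres and should be unaffected. The step needs hydrogen-atom transfer at the electron-rich methallyl alkene and not at the enynoate, which alkene electronics and high dilution should secure, and it needs the (E)-geometry at C6=C7, which hydrogen delivery to the linear vinyl radical does not guarantee. Any (Z)-enoate should therefore be separated by chromatography and recycled by iodine-catalysed photoequilibration.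

Step 6
Reactants: 12 methyl (2E)-2-[(4S)-4-[(tert-butyldimethylsilyl)oxy]-2,6,6-trimethylcyclohex-2-en-1-ylidene]acetate
Product: 13 (2E)-2-[(4S)-4-[(tert-butyldimethylsilyl)oxy]-2,6,6-trimethylcyclohex-2-en-1-ylidene]ethan-1-ol
Conditions: i-Bu2AlH (2.5 equiv), CH2Cl2, –78 °C; aq. potassium sodium tartrate (KNaC4H4O6) work-up
Reagents that add atoms: none
Why: Low-temperature i-Bu2AlH reduction of a conjugated ester proceeds by 1,2-hydride delivery to the dienyl alcohol, and the tartrate work-up keeps the acid-labile allylic system away from protic acid.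

Step 7
Reactants: 13 (2E)-2-[(4S)-4-[(tert-butyldimethylsilyl)oxy]-2,6,6-trimethylcyclohex-2-en-1-ylidene]ethan-1-ol
Product: 14 (2E)-2-[(4S)-4-[(tert-butyldimethylsilyl)oxy]-2,6,6-trimethylcyclohex-2-en-1-ylidene]acetaldehyde
Conditions: activated MnO2 (excess), CH2Cl2, rt, dark
Reagents that add atoms: none
Why: MnO2 oxidation of a dienylic alcohol under neutral conditions gives the conjugated dienal without over-oxidation and without an acid that could ionise the C3 silyl ether.

Step 8
Reactants: 14 (2E)-2-[(4S)-4-[(tert-butyldimethylsilyl)oxy]-2,6,6-trimethylcyclohex-2-en-1-ylidene]acetaldehyde; 15 2-(triphenylphosphoranylidene)propanal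
Product: 16 (2E,4E)-4-[(4S)-4-[(tert-butyldimethylsilyl)oxy]-2,6,6-trimethylcyclohex-2-en-1-ylidene]-2-methylbut-2-enal
Conditions: 15 (2 equiv), toluene, 90 °C, dark
Reagents that add atoms: 2-(triphenylphosphoranylidene)propanal (15), CC(C=O)=P(c1ccccc1)(c1ccccc1)c1ccccc1
Why: Wittig olefination with a formyl-stabilised ylide is (E)-selective for the trisubstituted C8=C9 bond and should stop after one addition because the α-methyl trienal formed is less electrophilic than the dienal consumed.

Step 9
Reactants: 16 (2E,4E)-4-[(4S)-4-[(tert-butyldimethylsilyl)oxy]-2,6,6-trimethylcyclohex-2-en-1-ylidene]-2-methylbut-2-enal; 17 diethyl [2-(methoxy(methyl)amino)-2-oxoethyl]phosphonate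
Product: 19 (2E,4E,6E)-6-[(4S)-4-[(tert-butyldimethylsilyl)oxy]-2,6,6-trimethylcyclohex-2-en-1-ylidene]-N-methoxy-N,4-dimethylhexa-2,4-dienamide, via sodium phosphonate carbanion 18 (not isolated)
Conditions: 17 (1.3 equiv), NaH, THF, 0 °C; then 16, 0 °C to rt
Reagents that add atoms: diethyl [2-(methoxy(methyl)amino)-2-oxoethyl]phosphonate (17), CCOP(=O)(OCC)CC(=O)N(C)OC
Why: Horner–Wadsworth–Emmons olefination with a Weinreb-amide phosphonate gives the (E)-C10=C11 bond under thermodynamic control of the oxaphosphetane, and, unlike a formyl ylide, the amide product cannot be homologated a second time.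

Step 10
Reactants: 19 (2E,4E,6E)-6-[(4S)-4-[(tert-butyldimethylsilyl)oxy]-2,6,6-trimethylcyclohex-2-en-1-ylidene]-N-methoxy-N,4-dimethylhexa-2,4-dienamide
Product: 20 (2E,4E,6E)-6-[(4S)-4-[(tert-butyldimethylsilyl)oxy]-2,6,6-trimethylcyclohex-2-en-1-ylidene]-4-methylhexa-2,4-dienal
Conditions: i-Bu2AlH (1.3 equiv), THF, –78 °C; aq. potassium sodium tartrate (KNaC4H4O6) work-up
Reagents that add atoms: none
Why: Weinreb amide reduction, in which hydride addition gives a chelated aluminium hemiaminal that survives until work-up, so the aldehyde is released only after the hydride is quenched and is not over-reduced.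

Step 11
Reactants: 20 (2E,4E,6E)-6-[(4S)-4-[(tert-butyldimethylsilyl)oxy]-2,6,6-trimethylcyclohex-2-en-1-ylidene]-4-methylhexa-2,4-dienal; 15 2-(triphenylphosphoranylidene)propanal
Product: 21 (2E,4E,6E,8E)-8-[(4S)-4-[(tert-butyldimethylsilyl)oxy]-2,6,6-trimethylcyclohex-2-en-1-ylidene]-2,6-dimethylocta-2,4,6-trienal
Conditions: 15 (2 equiv), toluene, 85 °C, dark
Reagents that add atoms: 2-(triphenylphosphoranylidene)propanal (15), CC(C=O)=P(c1ccccc1)(c1ccccc1)c1ccccc1
Why: Second Wittig olefination with the same formyl-stabilised ylide, (E)-selective at C12=C13 and self-limiting because the α-methyl pentaenal product is less reactive than the α-unsubstituted tetraenal.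

Step 12
Reactants: 21 (2E,4E,6E,8E)-8-[(4S)-4-[(tert-butyldimethylsilyl)oxy]-2,6,6-trimethylcyclohex-2-en-1-ylidene]-2,6-dimethylocta-2,4,6-trienal; 22 iodoform
Product: 23 tert-butyl{[(1S,4E)-4-[(2E,4E,6E,8E)-9-iodo-3,7-dimethylnona-2,4,6,8-tetraen-1-ylidene]-3,5,5-trimethylcyclohex-2-en-1-yl]oxy}dimethylsilane
Conditions: CrCl2 (8 equiv), CHI3 (2 equiv), THF/1,4-dioxane 1:6, 0 °C to rt, dark
Reagents that add atoms: iodoform (22), IC(I)I
Why: Takai iodo-olefination, in which the geminal dichromium species from CHI3 and CrCl2 adds to the aldehyde and eliminates to the (E)-alkenyl iodide at C14=C15 under non-basic conditions.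

Step 13
Reactants: 23 tert-butyl{[(1S,4E)-4-[(2E,4E,6E,8E)-9-iodo-3,7-dimethylnona-2,4,6,8-tetraen-1-ylidene]-3,5,5-trimethylcyclohex-2-en-1-yl]oxy}dimethylsilane (half of the material); 24 hexamethylditin
Product: 25 trimethyl[(1E,3E,5E,7E,9E)-9-[(4S)-4-[(tert-butyldimethylsilyl)oxy]-2,6,6-trimethylcyclohex-2-en-1-ylidene]-3,7-dimethylnona-1,3,5,7-tetraen-1-yl]stannane
Conditions: Me3SnSnMe3 (2 equiv), Pd(PPh3)4 (5 mol %), THF, 50 °C, dark
Reagents that add atoms: hexamethylditin (24), C[Sn](C)(C)[Sn](C)(C)C
Why: Palladium-catalysed stannylation of an alkenyl iodide with a distannane (oxidative addition, tin–tin transmetallation, reductive elimination) retains the (E)-geometry, and any homocoupling that accompanies it produces 26 and is not a loss.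

Step 14
Reactants: 23 tert-butyl{[(1S,4E)-4-[(2E,4E,6E,8E)-9-iodo-3,7-dimethylnona-2,4,6,8-tetraen-1-ylidene]-3,5,5-trimethylcyclohex-2-en-1-yl]oxy}dimethylsilane; 25 trimethyl[(1E,3E,5E,7E,9E)-9-[(4S)-4-[(tert-butyldimethylsilyl)oxy]-2,6,6-trimethylcyclohex-2-en-1-ylidene]-3,7-dimethylnona-1,3,5,7-tetraen-1-yl]stannane
Product: 26 (3S,3'S,6E,6'E)-3,3'-bis[(tert-butyldimethylsilyl)oxy]-4',5'-didehydro-4,5'-retro-β,β-carotene (all-E)
Conditions: Pd2(dba)3 (5 mol %), AsPh3 (40 mol %), NMP, rt to 40 °C, dark
Reagents that add atoms: none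
Why: Stille cross-coupling of an (E)-alkenyl iodide with an (E)-alkenylstannane under AsPh3-accelerated conditions forms the central C15–C15' sp2–sp2 bond with retention at both carbons, the standard union of polyene halves.

Step 15
Reactants: 26 (3S,3'S,6E,6'E)-3,3'-bis[(tert-butyldimethylsilyl)oxy]-4',5'-didehydro-4,5'-retro-β,β-carotene
Product: 27 (3S,3'S,6E,6'E)-4',5'-didehydro-4,5'-retro-β,β-carotene-3,3'-diol (all-E; the target)
Conditions: Bu4NF (4 equiv), THF, 0 °C to rt, dark; pH 7 buffer work-up
Reagents that add atoms: none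
Why: Fluoride-driven desilylation (strong Si–F bond) removes both secondary silyl ethers without acid, which the polyene-conjugated allylic alcohols would not tolerate, and does not touch the C3 and C3' stereocentres.

Compound list
1 | (2Z)-3-methylpent-2-en-4-yn-1-ol | C#C/C(C)=C\CO | starting material
2 | (2Z)-3-methylpent-2-en-4-ynal | C#C/C(C)=C\C=O | intermediate
3 | 2-methylallylmagnesium chloride | CC(=C)C[Mg]Cl | starting material
4 | (2-methylprop-2-en-1-yl)bis[(1R,2S,3R,5R)-2,6,6-trimethylbicyclo[3.1.1]heptan-3-yl]borane | CC(=C)CB([C@@H]1C[C@@H]2C[C@@H](C2(C)C)[C@H]1C)[C@@H]1C[C@@H]2C[C@@H](C2(C)C)[C@H]1C | intermediate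
5 | (4S,5Z)-2,6-dimethylocta-1,5-dien-7-yn-4-yl bis[(1R,2S,3R,5R)-2,6,6-trimethylbicyclo[3.1.1]heptan-3-yl]borinate | C=C(C)C[C@H](OB([C@@H]1C[C@@H]2C[C@@H](C2(C)C)[C@H]1C)[C@@H]1C[C@@H]2C[C@@H](C2(C)C)[C@H]1C)/C=C(C)\C#C | intermediate
6 | (4S,5Z)-2,6-dimethylocta-1,5-dien-7-yn-4-ol | C=C(C)C[C@H](O)/C=C(C)\C#C | intermediate
7 | tert-butyldimethylsilyl chloride | CC(C)(C)[Si](C)(C)Cl | starting material
8 | tert-butyl{[(4S,5Z)-2,6-dimethylocta-1,5-dien-7-yn-4-yl]oxy}dimethylsilane | C=C(C)C[C@H](O[Si](C)(C)C(C)(C)C)/C=C(C)\C#C | intermediate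
9 | methyl chloroformate | COC(=O)Cl | starting material
10 | {(3Z,5S)-5-[(tert-butyldimethylsilyl)oxy]-3,7-dimethylocta-3,7-dien-1-yn-1-yl}lithium | C=C(C)C[C@H](O[Si](C)(C)C(C)(C)C)/C=C(C)\C#C[Li] | intermediate
11 | methyl (4Z,6S)-6-[(tert-butyldimethylsilyl)oxy]-4,8-dimethylnona-4,8-dien-2-ynoate | C=C(C)C[C@H](O[Si](C)(C)C(C)(C)C)/C=C(C)\C#CC(=O)OC | intermediate
12 | methyl (2E)-2-[(4S)-4-[(tert-butyldimethylsilyl)oxy]-2,6,6-trimethylcyclohex-2-en-1-ylidene]acetate | CC1=C[C@@H](O[Si](C)(C)C(C)(C)C)CC(C)(C)\C1=C/C(=O)OC | intermediate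
13 | (2E)-2-[(4S)-4-[(tert-butyldimethylsilyl)oxy]-2,6,6-trimethylcyclohex-2-en-1-ylidene]ethan-1-ol | CC1=C[C@@H](O[Si](C)(C)C(C)(C)C)CC(C)(C)\C1=C/CO | intermediate
14 | (2E)-2-[(4S)-4-[(tert-butyldimethylsilyl)oxy]-2,6,6-trimethylcyclohex-2-en-1-ylidene]acetaldehyde | CC1=C[C@@H](O[Si](C)(C)C(C)(C)C)CC(C)(C)\C1=C/C=O | intermediate
15 | 2-(triphenylphosphoranylidene)propanal | CC(C=O)=P(c1ccccc1)(c1ccccc1)c1ccccc1 | starting material
16 | (2E,4E)-4-[(4S)-4-[(tert-butyldimethylsilyl)oxy]-2,6,6-trimethylcyclohex-2-en-1-ylidene]-2-methylbut-2-enal | CC1=C[C@@H](O[Si](C)(C)C(C)(C)C)CC(C)(C)\C1=C/C=C(C)/C=O | intermediate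
17 | diethyl [2-(methoxy(methyl)amino)-2-oxoethyl]phosphonate | CCOP(=O)(OCC)CC(=O)N(C)OC | starting material
18 | sodium salt of the carbanion of 17 | CCOP(=O)(OCC)[CH-]C(=O)N(C)OC.[Na+] | intermediate
19 | (2E,4E,6E)-6-[(4S)-4-[(tert-butyldimethylsilyl)oxy]-2,6,6-trimethylcyclohex-2-en-1-ylidene]-N-methoxy-N,4-dimethylhexa-2,4-dienamide | CC1=C[C@@H](O[Si](C)(C)C(C)(C)C)CC(C)(C)\C1=C/C=C(C)/C=C/C(=O)N(C)OC | intermediate
20 | (2E,4E,6E)-6-[(4S)-4-[(tert-butyldimethylsilyl)oxy]-2,6,6-trimethylcyclohex-2-en-1-ylidene]-4-methylhexa-2,4-dienal | CC1=C[C@@H](O[Si](C)(C)C(C)(C)C)CC(C)(C)\C1=C/C=C(C)/C=C/C=O | intermediate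
21 | (2E,4E,6E,8E)-8-[(4S)-4-[(tert-butyldimethylsilyl)oxy]-2,6,6-trimethylcyclohex-2-en-1-ylidene]-2,6-dimethylocta-2,4,6-trienal | CC1=C[C@@H](O[Si](C)(C)C(C)(C)C)CC(C)(C)\C1=C/C=C(C)/C=C/C=C(C)/C=O | intermediate
22 | iodoform | IC(I)I | starting material
23 | tert-butyl{[(1S,4E)-4-[(2E,4E,6E,8E)-9-iodo-3,7-dimethylnona-2,4,6,8-tetraen-1-ylidene]-3,5,5-trimethylcyclohex-2-en-1-yl]oxy}dimethylsilane | CC1=C[C@@H](O[Si](C)(C)C(C)(C)C)CC(C)(C)\C1=C/C=C(C)/C=C/C=C(C)/C=C/I | intermediate
24 | hexamethylditin | C[Sn](C)(C)[Sn](C)(C)C | starting material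
25 | trimethyl[(1E,3E,5E,7E,9E)-9-[(4S)-4-[(tert-butyldimethylsilyl)oxy]-2,6,6-trimethylcyclohex-2-en-1-ylidene]-3,7-dimethylnona-1,3,5,7-tetraen-1-yl]stannane | CC1=C[C@@H](O[Si](C)(C)C(C)(C)C)CC(C)(C)\C1=C/C=C(C)/C=C/C=C(C)/C=C/[Sn](C)(C)C | intermediate
26 | (3S,3'S,6E,6'E)-3,3'-bis[(tert-butyldimethylsilyl)oxy]-4',5'-didehydro-4,5'-retro-β,β-carotene | CC1=C[C@@H](O[Si](C)(C)C(C)(C)C)CC(C)(C)\C1=C/C=C(C)/C=C/C=C(C)/C=C/C=C/C(C)=C/C=C/C(C)=C/C=C1/C(C)=C[C@@H](O[Si](C)(C)C(C)(C)C)CC1(C)C | intermediate
27 | (3S,3'S,6E,6'E)-4',5'-didehydro-4,5'-retro-β,β-carotene-3,3'-diol | CC1=C[C@@H](O)CC(C)(C)\C1=C/C=C(C)/C=C/C=C(C)/C=C/C=C/C(C)=C/C=C/C(C)=C/C=C1/C(C)=C[C@@H](O)CC1(C)C | target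

Total step count: 15. Longest linear sequence: 15 steps (1 to 27; steps 13 and 14 both draw on iodide 23).

Steps most likely to fail

Step 5. Hydrogen-atom transfer may go to the enynoate π-system, or the tertiary radical may be reduced before it cyclises, and hydrogen delivery to the vinyl radical may give poor control of the C6=C7 geometry. The fallback sets out from 11 and comes back at 12 by a polar organopalladium closure of the same C1–C6 bond. Conjugate hydroiodination of the alkynoate (NaI, AcOH, MeCN, 50 °C; anti addition of HI) should give methyl (2Z,4Z,6S)-6-[(tert-butyldimethylsilyl)oxy]-3-iodo-4,8-dimethylnona-2,4,8-trienoate F1. A reductive Heck cyclisation (Pd(OAc)2, PPh3, HCO2Na, Et4NCl, DMF, 80 °C) then closes the ring by 6-exo-trig carbopalladation of the methallyl alkene. The neopentyl palladium intermediate has no β-hydrogen and is reduced by formate to the second methyl group. Oxidative addition and insertion go with retention at C6, so the (Z)-iodide maps onto the (E)-enoate 12 and the geometry problem is removed.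

Step 12. The chromium-mediated olefination of the long polyenal may lose E-selectivity at C14=C15, and the Lewis-acidic trivalent chromium salts may ionise the allylic silyl ether. The fallback sets out from 21 and comes back at 23 through an alkyne. Colvin homologation (Me3SiCHN2, LiN(i-Pr)2, THF, –78 °C to rt) should give the terminal alkyne tert-butyl{[(1S,4E)-4-[(2E,4E,6E)-3,7-dimethylnona-2,4,6-trien-8-yn-1-ylidene]-3,5,5-trimethylcyclohex-2-en-1-yl]oxy}dimethylsilane F2. Hydrozirconation with Cp2Zr(H)Cl (THF, rt; syn addition, zirconium at the terminal carbon) followed by iodinolysis (I2, 0 °C) then fixes the (E)-alkenyl iodide 23 by the mechanism of addition, not by an elimination.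

Step 14. Tin-to-palladium transmetallation of the long polyenyl stannane may be slow, leaving time for geometric scrambling and reductive loss of iodine from the polyenyl palladium intermediate. The fallback sets out from 25 and comes back at 26: copper-mediated oxidative homocoupling of the alkenylstannane (CuCl, DMF, rt) uses the symmetry of the target, needs neither palladium nor the iodide partner, and makes no new compound (F0).

Further compounds
F1 | step 5 | methyl (2Z,4Z,6S)-6-[(tert-butyldimethylsilyl)oxy]-3-iodo-4,8-dimethylnona-2,4,8-trienoate | C=C(C)C[C@H](O[Si](C)(C)C(C)(C)C)/C=C(C)\C(I)=C\C(=O)OC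
F2 | step 12 | tert-butyl{[(1S,4E)-4-[(2E,4E,6E)-3,7-dimethylnona-2,4,6-trien-8-yn-1-ylidene]-3,5,5-trimethylcyclohex-2-en-1-yl]oxy}dimethylsilane | CC1=C[C@@H](O[Si](C)(C)C(C)(C)C)CC(C)(C)\C1=C/C=C(C)/C=C/C=C(C)/C#C
F0 | step 14 | none | none
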